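**Retrosynthetic overview**
- The C5–O bond is cut last. It is made by C4-carbonyl-directed C–H oxygenation of 3,2'-dihydroxy-7,8,4'-trimethoxyflavone.
- That flavonol is opened at O1–C2 and C3–O, which leads back to a 2'-hydroxychalcone (oxidative cyclisation of Algar–Flynn–Oyamada type).
- The chalcone is cut at Cα=Cβ (Claisen–Schmidt condensation). This gives 2'-hydroxy-3',4'-dimethoxyacetophenone (ring A) and MOM-protected 2-hydroxy-4-methoxybenzaldehyde (ring B).
- Ring order: rings A and B are bought as arenes, and ring C is the only ring formed (step 2). The 5-OH is added afterwards because the ring C carbonyl directs it.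

Assumption: the SMILES contains no stereocentre and no hindered axis, so the target is achiral and no enantiocontrol is needed. The only stereoelement in the route is the transient E-alkene of the chalcone.

**Step 1**
Reactants: 1 2-hydroxy-4-methoxybenzaldehyde
Product: 2 4-methoxy-2-(methoxymethoxy)benzaldehyde
Conditions: MOMCl (1.3 equiv), K2CO3 (2 equiv), acetone, 0 °C to rt, 6 h
Reagents that add atoms: chloromethyl methyl ether (MOMCl), COCCl
Why: Williamson-type O-alkylation of the phenoxide with the very electrophilic chloromethyl ether, under conditions that leave the aldehyde and the aryl methyl ether untouched.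

**Step 2**
Reactants: 2 4-methoxy-2-(methoxymethoxy)benzaldehyde; 3 1-(2-hydroxy-3,4-dimethoxyphenyl)ethanone
Product: 6 3-hydroxy-2-(2-hydroxy-4-methoxyphenyl)-7,8-dimethoxy-4H-chromen-4-one, via MOM chalcone 4 (not isolated), via MOM flavonol 5 (not isolated)
Conditions: KOH (50% aq., 6 equiv), EtOH, rt, 24 h; 30% H2O2 (6 equiv), 0 °C to rt, 4 h; Na2SO3 quench; conc. HCl to pH 1, 55 °C, 2 h
Reagents that add atoms: hydrogen peroxide, OO
Why: Claisen–Schmidt condensation gives the E-chalcone, whose phenoxide closes ring C at Cβ while Cα is oxygenated by hydroperoxide (Algar–Flynn–Oyamada reaction, which gives the flavonol rather than the aurone when ring A has no 6'-substituent), and acidifying the peroxide-free pot hydrolyses the MOM acetal that had kept the ring B phenol from deactivating the aldehyde and attacking the oxidised enone.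

**Step 3**
Reactants: 6 3-hydroxy-2-(2-hydroxy-4-methoxyphenyl)-7,8-dimethoxy-4H-chromen-4-one
Product: 9 3,5,2'-trihydroxy-7,8,4'-trimethoxyflavone, via bis(trifluoroacetate) 7 (not isolated), via tris(trifluoroacetate) 8 (not isolated)
Conditions: (CF3CO)2O/CF3CO2H (1:2), rt, 30 min; [RuCl2(p-cymene)]2 (5 mol %), PhI(OCOCF3)2 (1.5 equiv), 60 °C, 8 h; evaporate; MeOH, rt, 1 h
Reagents that add atoms: bis(trifluoroacetoxy)iodobenzene, PhI(OCOCF3)2, O=C(OI(OC(=O)C(F)(F)F)c1ccccc1)C(F)(F)F (its trifluoroacetate oxygen becomes O5); trifluoroacetic anhydride, O=C(OC(=O)C(F)(F)F)C(F)(F)F (atoms only in 7 and 8, lost again before 9)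
Why: Proposed new method: transient double O-trifluoroacetylation turns the metal-sequestering 3-hydroxy-4-keto chelate and the oxidisable 2'-phenol of a free flavonol into inert esters, so the C4 carbonyl can bind Ru(O2CCF3)2(p-cymene) formed in situ (divalent ruthenium) and bring about carboxylate-assisted metalation of the only C–H it can reach (peri C5–H, para to the 8-methoxy donor, five-membered ruthenacycle), after which oxidation by the trivalent iodine reagent to tetravalent ruthenium and C–O reductive elimination give the 5-trifluoroacetate, which cannot over-oxidise to the 5,8-quinone and is released with the other two esters by methanolysis; the closest known reaction type is ketone-directed ruthenium- or palladium-catalysed ortho C–H oxygenation of aryl ketones, including C5 hydroxylation of simple flavones and chromones, which to my knowledge has not been shown on flavonols or on polymethoxylated substrates of this kind.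

**Compound list**
1 | 2-hydroxy-4-methoxybenzaldehyde | COc1ccc(C=O)c(O)c1 | starting material
2 | 4-methoxy-2-(methoxymethoxy)benzaldehyde | COCOc1cc(OC)ccc1C=O | intermediate
3 | 1-(2-hydroxy-3,4-dimethoxyphenyl)ethanone (2'-hydroxy-3',4'-dimethoxyacetophenone) | CC(=O)c1ccc(OC)c(OC)c1O | starting material
4 | (E)-1-(2-hydroxy-3,4-dimethoxyphenyl)-3-[4-methoxy-2-(methoxymethoxy)phenyl]prop-2-en-1-one (MOM chalcone) | COCOc1cc(OC)ccc1/C=C/C(=O)c1ccc(OC)c(OC)c1O | intermediate
5 | 3-hydroxy-7,8-dimethoxy-2-[4-methoxy-2-(methoxymethoxy)phenyl]-4H-chromen-4-one (MOM flavonol) | COCOc1cc(OC)ccc1-c1oc2c(OC)c(OC)ccc2c(=O)c1O | intermediate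
6 | 3-hydroxy-2-(2-hydroxy-4-methoxyphenyl)-7,8-dimethoxy-4H-chromen-4-one (3,2'-dihydroxy-7,8,4'-trimethoxyflavone) | COc1ccc(-c2oc3c(OC)c(OC)ccc3c(=O)c2O)c(O)c1 | intermediate
7 | 3,2'-bis(trifluoroacetoxy)-7,8,4'-trimethoxyflavone (bis(trifluoroacetate)) | COc1ccc(-c2oc3c(OC)c(OC)ccc3c(=O)c2OC(=O)C(F)(F)F)c(OC(=O)C(F)(F)F)c1 | intermediate
8 | 3,5,2'-tris(trifluoroacetoxy)-7,8,4'-trimethoxyflavone (tris(trifluoroacetate)) | COc1ccc(-c2oc3c(OC)c(OC)cc(OC(=O)C(F)(F)F)c3c(=O)c2OC(=O)C(F)(F)F)c(OC(=O)C(F)(F)F)c1 | intermediate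
9 | 3,5,2'-trihydroxy-7,8,4'-trimethoxyflavone | COc1ccc(-c2oc3c(OC)c(OC)cc(O)c3c(=O)c2O)c(O)c1 | target

**Total step count:** 3. **Longest linear sequence:** 3 (1 → 2 → 6 → 9; compound 3 enters at step 2).

**Steps most likely to fail**

Step 3 (the proposed new step) carries the highest risk.
- The trivalent iodine oxidant may attack the methoxylated rings.
- Traces of unmasked flavonol may tie up ruthenium.
- Protonation of the chromone in CF3CO2H may slow metalation.

The fallback uses known chemistry only and carries the 5-oxygen in from the start instead of installing it.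
- It sets out from 2, which is condensed (KOH, EtOH, rt) with purchased 1-(2-hydroxy-3,4,6-trimethoxyphenyl)ethanone F1. This gives (E)-1-(2-hydroxy-3,4,6-trimethoxyphenyl)-3-[4-methoxy-2-(methoxymethoxy)phenyl]prop-2-en-1-one F2.
- Algar–Flynn–Oyamada oxidation (H2O2, NaOH, MeOH, 0 °C) follows, and the aurone by-product is removed by chromatography. The product is 3-hydroxy-5,7,8-trimethoxy-2-[4-methoxy-2-(methoxymethoxy)phenyl]-4H-chromen-4-one F3.
- Chelation-controlled cleavage of the peri 5-methyl ether with BCl3 (CH2Cl2, −20 to 0 °C) comes next. Treatment with 2 M HCl/MeOH at 50 °C then breaks the boron chelate and removes the MOM group.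
- The fallback comes back to the route at 9.

Step 2 is the second risk. The oxidative cyclisation of an ortho-substituted, electron-rich chalcone may give a low yield, and running three operations in one pot may be messy. The fallback separates ring closure from C3 oxygenation.
- It sets out from 4, isolated by neutralising after the aldol stage.
- Treatment with I2 (1.1 equiv) in pyridine at 95 °C gives cyclodehydrogenation, and the base keeps the MOM group on. The product is 7,8-dimethoxy-2-[4-methoxy-2-(methoxymethoxy)phenyl]-4H-chromen-4-one F4.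
- Dimethyldioxirane (acetone/CH2Cl2, 0 °C) epoxidises the C2=C3 bond. This gives racemic 2,3-epoxy-7,8-dimethoxy-2-[4-methoxy-2-(methoxymethoxy)phenyl]chroman-4-one F5.
- Catalytic p-TsOH opens the epoxide to the flavonol.
- The fallback comes back to the route at 5, which HCl in MeOH converts to 6 as in step 2.

Step 1 is the third risk. Alkylation of the hydrogen-bonded phenol may be incomplete, MOMCl varies in quality and is hazardous, and the acetal could leak during later handling. The fallback changes the protecting-group strategy to a hydrogenolysis-labile ether.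
- It sets out from 1, which with BnBr and K2CO3 in DMF gives 2-(benzyloxy)-4-methoxybenzaldehyde F6.
- Condensation with 3 (KOH, EtOH) gives (E)-3-[2-(benzyloxy)-4-methoxyphenyl]-1-(2-hydroxy-3,4-dimethoxyphenyl)prop-2-en-1-one F7.
- H2O2/NaOH converts this to 2-[2-(benzyloxy)-4-methoxyphenyl]-3-hydroxy-7,8-dimethoxy-4H-chromen-4-one F8.
- H2 (1 atm) over 10% Pd/C in EtOAc/MeOH removes the benzyl group.
- The fallback comes back to the route at 6.

**Further compounds**
F1 | step 3 | 1-(2-hydroxy-3,4,6-trimethoxyphenyl)ethanone | CC(=O)c1c(OC)cc(OC)c(OC)c1O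
F2 | step 3 | (E)-1-(2-hydroxy-3,4,6-trimethoxyphenyl)-3-[4-methoxy-2-(methoxymethoxy)phenyl]prop-2-en-1-one | COCOc1cc(OC)ccc1/C=C/C(=O)c1c(OC)cc(OC)c(OC)c1O
F3 | step 3 | 3-hydroxy-5,7,8-trimethoxy-2-[4-methoxy-2-(methoxymethoxy)phenyl]-4H-chromen-4-one | COCOc1cc(OC)ccc1-c1oc2c(OC)c(OC)cc(OC)c2c(=O)c1O
F4 | step 2 | 7,8-dimethoxy-2-[4-methoxy-2-(methoxymethoxy)phenyl]-4H-chromen-4-one | COCOc1cc(OC)ccc1-c1cc(=O)c2ccc(OC)c(OC)c2o1
F5 | step 2 | racemic 2,3-epoxy-7,8-dimethoxy-2-[4-methoxy-2-(methoxymethoxy)phenyl]chroman-4-one (cis-fused, one enantiomer drawn) | COCOc1cc(OC)ccc1[C@@]12Oc3c(OC)c(OC)ccc3C(=O)[C@@H]1O2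
F6 | step 1 | 2-(benzyloxy)-4-methoxybenzaldehyde | COc1ccc(C=O)c(OCc2ccccc2)c1
F7 | step 1 | (E)-3-[2-(benzyloxy)-4-methoxyphenyl]-1-(2-hydroxy-3,4-dimethoxyphenyl)prop-2-en-1-one | COc1ccc(/C=C/C(=O)c2ccc(OC)c(OC)c2O)c(OCc2ccccc2)c1
F8 | step 1 | 2-[2-(benzyloxy)-4-methoxyphenyl]-3-hydroxy-7,8-dimethoxy-4H-chromen-4-one | COc1ccc(-c2oc3c(OC)c(OC)ccc3c(=O)c2O)c(OCc2ccccc2)c1
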